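The C3–C3'' bond with its neighbours C4, C4'', C2 and C2'' is a hidden 2,3-bis(4-methoxybenzylidene)succinic acid, so both chromanones are grown on a Stobbe-derived diacid by two phenol annulations. The key step exploits the 1,3-relationship of O1'' and C4a'' on ring A of unit 2 against C2'' and C4'' of its ring C: the resolved unit-1 acid is esterified in situ with symmetric 3,5-dimethoxyphenol, a Fries shift moves the acyl carbon C4'' to the ortho carbon C4a'', and the released phenol oxygen closes the pyranone by oxa-Michael addition to C2'', which also sets C2'' and C3''. The precursor is an α-(flavanon-3-yl)-4-methoxycinnamic acid.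

Key step: step 5

Remark on numbering: unit 1 is the 5,7-dioxygenated flavanone (O1, C2, C3, C4, C4a, C8a; rings A, C, B); unit 2 is the 5-hydroxy-7-methoxyflavanone and carries the same locants with a double prime.

Remark on the chemistry: the phenol that delivers O1'' and C4a'' is used as 3,5-dimethoxyphenol, whose two ortho carbons are equivalent. The methyl group on O5'' is a protecting group, cleaved in the last step by chelation control. The hydroxyls of unit 1 travel as benzyl ethers. The single enantiomer is secured by resolving the unit-1 acid in step 4.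

Step 1
Reactants: 1 diethyl succinate; 2 4-methoxybenzaldehyde (2 equiv)
Product: 4 (2E,3E)-2,3-bis(4-methoxybenzylidene)succinic acid, via half-ester 3 (not isolated)
Conditions: NaOEt (3 equiv), EtOH, reflux; then aq. HCl
Reagents that add atoms: none
Why: Double Stobbe condensation: each succinate α-carbon adds to the aldehyde, the alkoxide lactonises onto the distal ester and E1cB ring opening gives an E-arylidene carboxylate, so both esters end as carboxylates and the C4–C3–C3''–C4'' backbone with both future C2 carbons is in place.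

Step 2
Reactants: 4 (2E,3E)-2,3-bis(4-methoxybenzylidene)succinic acid
Product: 5 (3E,4E)-3,4-bis(4-methoxybenzylidene)oxolane-2,5-dione
Conditions: AcCl, reflux, exclusion of light
Reagents that add atoms: none
Why: Acetyl chloride dehydrates the 1,4-diacid to the five-membered anhydride (standard fulgide formation), which activates both carboxyl carbons equally and should leave the E,E-diene untouched.

Step 3
Reactants: 5 (3E,4E)-3,4-bis(4-methoxybenzylidene)oxolane-2,5-dione; 6 3,5-bis(benzyloxy)phenol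
Product: 8 rac-(E)-2-[(2S*,3R*)-5,7-bis(benzyloxy)-2-(4-methoxyphenyl)-4-oxochroman-3-yl]-3-(4-methoxyphenyl)prop-2-enoic acid, via keto acid 7 (not isolated)
Conditions: BF3·OEt2, CH2Cl2, 0 °C → rt; then NaOAc, MeOH–H2O, 40 °C; then 1 M HCl
Reagents that add atoms: none
Why: Friedel–Crafts acylation of the phenol at either of its two equivalent ortho carbons by the symmetric anhydride gives the 2-hydroxyaryl ketone 7, whose phenol closes by 6-endo-trig oxa-Michael addition onto the adjacent benzylidene carbon; C2 forms as the racemate, C3 is set trans to the C2 aryl group by thermodynamic protonation, and the carboxyl group left over is the acyl donor for step 5.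

Step 4
Reactants: 8 rac-(E)-2-[(2S*,3R*)-5,7-bis(benzyloxy)-2-(4-methoxyphenyl)-4-oxochroman-3-yl]-3-(4-methoxyphenyl)prop-2-enoic acid
Product: 9 (E)-2-[(2S,3R)-5,7-bis(benzyloxy)-2-(4-methoxyphenyl)-4-oxochroman-3-yl]-3-(4-methoxyphenyl)prop-2-enoic acid
Conditions: preparative SFC on amylose tris(3,5-dimethylphenylcarbamate), CO2–MeOH (0.1% HCO2H)
Reagents that add atoms: none
Why: Chromatographic resolution on a chiral stationary phase separates the configurationally stable trans enantiomers; the absolute configuration is to be assigned by ECD or X-ray, and the antipode can be racemised by base through reversible ring opening and recycled.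

Step 5
Reactants: 9 (E)-2-[(2S,3R)-5,7-bis(benzyloxy)-2-(4-methoxyphenyl)-4-oxochroman-3-yl]-3-(4-methoxyphenyl)prop-2-enoic acid; 10 3,5-dimethoxyphenol
Product: 14 (2S,3R)-5,7-bis(benzyloxy)-3-[(2S,3R)-5,7-dimethoxy-2-(4-methoxyphenyl)-4-oxochroman-3-yl]-2-(4-methoxyphenyl)chroman-4-one, via acid chloride 11 (not isolated), via aryl ester 12 (not isolated), via hydroxychalcone 13 (not isolated)
Conditions: (COCl)2, cat. DMF, CH2Cl2, 0 °C → rt, evaporate; 10, Et3N, CH2Cl2, 0 °C; then BF3·OEt2 (excess), 0 → 40 °C; then NaOAc, MeOH, 40 °C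
Reagents that add atoms: none
Why: Acid chloride 11 acylates the phenol oxygen of 10 to give ester 12, a deliberate temporary O–C4'' bond; BF3·OEt2 then shifts the acyl group to one of the two equivalent ortho carbons (Fries rearrangement, C4''–C4a'' bond, ketone 13), and in buffered methanol the released phenol oxygen adds to the benzylidene carbon (O1''–C2'' bond), so the oxygen formally moves from C4'' to C2''. The closest known reaction type is the Friedel–Crafts/Fries acylation–oxa-Michael synthesis of flavanones from phenols and cinnamoyl chlorides. Ring C of unit 2 (O1'', C2'', C3'', C4'', C4a'', C8a'') closes in the 6-endo-trig mode. C2'' is set by 1,3-induction from C3: A(1,3) strain with the cis anisyl group on C2'' should keep the branched C2 in the enone plane and leave only C3–H and the flat C4 carbonyl beside the anisyl group, so O1'' adds to the C3–H face (2''S), and C3'' then equilibrates through the enol to the trans, diequatorial 3''R arrangement. The step needs ortho rather than para acyl migration (secured by the preference of the Fries shift for the chelating ortho position and by the twofold symmetry of 10), acyl migration rather than conjugate C-alkylation at C2'' (favoured by the aprotic Lewis acid at low temperature), and an intact unit 1 (no strong base is present and its 2,3-trans arrangement is the stable one).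

Step 6
Reactants: 14 (2S,3R)-5,7-bis(benzyloxy)-3-[(2S,3R)-5,7-dimethoxy-2-(4-methoxyphenyl)-4-oxochroman-3-yl]-2-(4-methoxyphenyl)chroman-4-one
Product: 15 ruixianglangdusu B, (2S,3R)-5,7-dihydroxy-3-[(2S,3R)-5-hydroxy-7-methoxy-2-(4-methoxyphenyl)-4-oxochroman-3-yl]-2-(4-methoxyphenyl)chroman-4-one
Conditions: BCl3, C6HMe5, CH2Cl2, −78 → 0 °C; then MeOH–H2O
Reagents that add atoms: none
Why: BCl3 cleaves both benzyl ethers (pentamethylbenzene traps the benzyl cation) and, through the boron chelate with the C4'' carbonyl, only the peri methyl ether on O5'', while the non-chelated methyl ethers on O7'' and on both B rings and the four stereocentres should stay untouched.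

Compound list
1 | diethyl succinate | CCOC(=O)CCC(=O)OCC | starting material
2 | 4-methoxybenzaldehyde | COc1ccc(C=O)cc1 | starting material
3 | (E)-3-(ethoxycarbonyl)-4-(4-methoxyphenyl)but-3-enoic acid | CCOC(=O)/C(=C/c1ccc(OC)cc1)CC(=O)O | intermediate
4 | (2E,3E)-2,3-bis(4-methoxybenzylidene)succinic acid | O=C(O)/C(=C/c1ccc(OC)cc1)C(=C\c1ccc(OC)cc1)/C(=O)O | intermediate
5 | (3E,4E)-3,4-bis(4-methoxybenzylidene)oxolane-2,5-dione | O=C1OC(=O)/C(=C/c2ccc(OC)cc2)/C1=C\c1ccc(OC)cc1 | intermediate
6 | 3,5-bis(benzyloxy)phenol | Oc1cc(OCc2ccccc2)cc(OCc2ccccc2)c1 | starting material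
7 | (2E,3E)-4-[2,4-bis(benzyloxy)-6-hydroxyphenyl]-2,3-bis(4-methoxybenzylidene)-4-oxobutanoic acid | O=C(c1c(O)cc(OCc2ccccc2)cc1OCc1ccccc1)/C(=C/c1ccc(OC)cc1)C(=C\c1ccc(OC)cc1)/C(=O)O | intermediate
8 | rac-(E)-2-[(2S*,3R*)-5,7-bis(benzyloxy)-2-(4-methoxyphenyl)-4-oxochroman-3-yl]-3-(4-methoxyphenyl)prop-2-enoic acid (racemate, both enantiomers written) | COc1ccc([C@H]2Oc3cc(OCc4ccccc4)cc(OCc4ccccc4)c3C(=O)[C@@H]2/C(C(=O)O)=C\c2ccc(OC)cc2)cc1.COc1ccc([C@@H]2Oc3cc(OCc4ccccc4)cc(OCc4ccccc4)c3C(=O)[C@H]2/C(C(=O)O)=C\c2ccc(OC)cc2)cc1 | intermediate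
9 | (E)-2-[(2S,3R)-5,7-bis(benzyloxy)-2-(4-methoxyphenyl)-4-oxochroman-3-yl]-3-(4-methoxyphenyl)prop-2-enoic acid | COc1ccc([C@H]2Oc3cc(OCc4ccccc4)cc(OCc4ccccc4)c3C(=O)[C@@H]2/C(C(=O)O)=C\c2ccc(OC)cc2)cc1 | intermediate
10 | 3,5-dimethoxyphenol | COc1cc(O)cc(OC)c1 | starting material
11 | (E)-2-[(2S,3R)-5,7-bis(benzyloxy)-2-(4-methoxyphenyl)-4-oxochroman-3-yl]-3-(4-methoxyphenyl)prop-2-enoyl chloride | COc1ccc([C@H]2Oc3cc(OCc4ccccc4)cc(OCc4ccccc4)c3C(=O)[C@@H]2/C(C(=O)Cl)=C\c2ccc(OC)cc2)cc1 | intermediate
12 | 3,5-dimethoxyphenyl (E)-2-[(2S,3R)-5,7-bis(benzyloxy)-2-(4-methoxyphenyl)-4-oxochroman-3-yl]-3-(4-methoxyphenyl)prop-2-enoate | COc1ccc([C@H]2Oc3cc(OCc4ccccc4)cc(OCc4ccccc4)c3C(=O)[C@@H]2/C(C(=O)Oc2cc(OC)cc(OC)c2)=C\c2ccc(OC)cc2)cc1 | intermediate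
13 | (E)-2-[(2S,3R)-5,7-bis(benzyloxy)-2-(4-methoxyphenyl)-4-oxochroman-3-yl]-1-(2-hydroxy-4,6-dimethoxyphenyl)-3-(4-methoxyphenyl)prop-2-en-1-one | COc1ccc([C@H]2Oc3cc(OCc4ccccc4)cc(OCc4ccccc4)c3C(=O)[C@@H]2/C(C(=O)c2c(O)cc(OC)cc2OC)=C\c2ccc(OC)cc2)cc1 | intermediate
14 | (2S,3R)-5,7-bis(benzyloxy)-3-[(2S,3R)-5,7-dimethoxy-2-(4-methoxyphenyl)-4-oxochroman-3-yl]-2-(4-methoxyphenyl)chroman-4-one | COc1ccc([C@H]2Oc3cc(OCc4ccccc4)cc(OCc4ccccc4)c3C(=O)[C@@H]2[C@H]2C(=O)c3c(OC)cc(OC)cc3O[C@@H]2c2ccc(OC)cc2)cc1 | intermediate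
15 | ruixianglangdusu B, (2S,3R)-5,7-dihydroxy-3-[(2S,3R)-5-hydroxy-7-methoxy-2-(4-methoxyphenyl)-4-oxochroman-3-yl]-2-(4-methoxyphenyl)chroman-4-one | COc1ccc([C@H]2Oc3cc(O)cc(O)c3C(=O)[C@@H]2[C@H]2C(=O)c3c(O)cc(OC)cc3O[C@@H]2c2ccc(OC)cc2)cc1 | target

Total step count: 6. Longest linear sequence: 6 steps (1 → 4 → 5 → 8 → 9 → 14 → 15).

Steps most likely to fail

1. Step 5 (key step). The main danger is poor facial selectivity in the oxa-Michael closure: the sense of 1,3-induction from C3 is argued from a conformational model and is not secured, and C3'' would follow a wrongly set C2''. Further dangers are conjugate C-alkylation of the electron-rich ring at C2'' outrunning the acyl shift, acyl migration to the para carbon, and Lewis-acid loss of the peri benzyl group. The fallback sets out from 9 and returns at 15. Acid 9 acylates 1,3,5-trimethoxybenzene (COc1cc(OC)cc(OC)c1; no free phenol, one kind of ring carbon) under TFAA in CH2Cl2 to give the 2,4,6-trimethoxyphenyl ketone F1. BCl3 with C6HMe5 at −78 → 0 °C removes both benzyl groups and, by chelation, one ortho methyl group to give the hydroxychalcone triol F2. NaOAc in MeOH closes ring C of unit 2 to the 5'',7''-di-O-methyl biflavanone F3. In this closure unit 1 is ionised at O7 and should resist ring opening, so only unit 2 closes reversibly and a wrong C2''/C3'' diastereomer can be separated, re-equilibrated and recycled. BCl3 at 0 °C then cleaves the peri methyl group on O5'' to give 15.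

2. Step 3. Possible failures are loss or migration of benzyl groups under the Lewis acid, acylation at the para carbon, and conjugate addition of the phenol ring carbon to a benzylidene carbon. The fallback sets out from 5 and returns at 8 through 7, replacing the Friedel–Crafts reaction by an organometallic acylation. 1,3,5-Tris(benzyloxy)benzene (c1ccc(COc2cc(OCc3ccccc3)cc(OCc3ccccc3)c2)cc1) is brominated with NBS to 2-bromo-1,3,5-tris(benzyloxy)benzene F4. Bromine–lithium exchange (n-BuLi, THF, −78 °C) and addition of the aryllithium to anhydride 5 should give the tris(benzyloxy)phenyl keto acid F5. MgBr2·OEt2 removes one ortho benzyl group by chelation to give 7, which closes to 8 with NaOAc in MeOH as in step 3.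

3. Step 6. Possible failures are over-demethylation at O7'' or at the B-ring ethers, C-benzylation of the electron-rich A rings, and Lewis-acid ring opening with epimerisation at C2 or C2''. The fallback sets out from 14 and returns at 15 in two milder stages. AlCl3 in MeCN at rt should cleave only the two chelated peri ethers (benzyl on O5, methyl on O5'') to give the 7-O-benzyl ether of the target F6. Neutral hydrogenolysis (H2, Pd/C, EtOAc) then removes the remaining benzyl group to give 15.

Further compounds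
F1 | step 5 | (E)-2-[(2S,3R)-5,7-bis(benzyloxy)-2-(4-methoxyphenyl)-4-oxochroman-3-yl]-3-(4-methoxyphenyl)-1-(2,4,6-trimethoxyphenyl)prop-2-en-1-one | COc1ccc([C@H]2Oc3cc(OCc4ccccc4)cc(OCc4ccccc4)c3C(=O)[C@@H]2/C(C(=O)c2c(OC)cc(OC)cc2OC)=C\c2ccc(OC)cc2)cc1
F2 | step 5 | (E)-2-[(2S,3R)-5,7-dihydroxy-2-(4-methoxyphenyl)-4-oxochroman-3-yl]-1-(2-hydroxy-4,6-dimethoxyphenyl)-3-(4-methoxyphenyl)prop-2-en-1-one | COc1ccc([C@H]2Oc3cc(O)cc(O)c3C(=O)[C@@H]2/C(C(=O)c2c(O)cc(OC)cc2OC)=C\c2ccc(OC)cc2)cc1
F3 | step 5 | (2S,3R)-5,7-dihydroxy-3-[(2S,3R)-5,7-dimethoxy-2-(4-methoxyphenyl)-4-oxochroman-3-yl]-2-(4-methoxyphenyl)chroman-4-one | COc1ccc([C@H]2Oc3cc(O)cc(O)c3C(=O)[C@@H]2[C@H]2C(=O)c3c(OC)cc(OC)cc3O[C@@H]2c2ccc(OC)cc2)cc1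
F4 | step 3 | 2-bromo-1,3,5-tris(benzyloxy)benzene | Brc1c(OCc2ccccc2)cc(OCc2ccccc2)cc1OCc1ccccc1
F5 | step 3 | (2E,3E)-2,3-bis(4-methoxybenzylidene)-4-oxo-4-[2,4,6-tris(benzyloxy)phenyl]butanoic acid | O=C(c1c(OCc2ccccc2)cc(OCc2ccccc2)cc1OCc1ccccc1)/C(=C/c1ccc(OC)cc1)C(=C\c1ccc(OC)cc1)/C(=O)O
F6 | step 6 | (2S,3R)-7-(benzyloxy)-5-hydroxy-3-[(2S,3R)-5-hydroxy-7-methoxy-2-(4-methoxyphenyl)-4-oxochroman-3-yl]-2-(4-methoxyphenyl)chroman-4-one | COc1ccc([C@H]2Oc3cc(OCc4ccccc4)cc(O)c3C(=O)[C@@H]2[C@H]2C(=O)c3c(O)cc(OC)cc3O[C@@H]2c2ccc(OC)cc2)cc1
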